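**Retrosynthetic overview**
1. Last bond: the C7–O ester, from the (7R)-azaphilone alcohol and linoleoyl chloride made in the flask from tert-butyl linoleate.
2. Linoleate chain: both Z-alkenes by Lindlar reduction of the 9,12-diyne; C8–C9 by alkyl Sonogashira coupling, C10–C11 by Cu-catalysed propargylation, C2–C3 by ester enolate alkylation.
3. Carbocycle (second ring, formed last): C4a=C5 by intramolecular Knoevenagel-type closure of a 3-acyl-4-pyranone that already carries the tertiary α-ketol.
4. C7 stereocentre (key step): catalytic enantioselective α-ketol 1,2-methyl shift of an achiral Me2C(OH)–CO–CO–pyranonyl diketone, which comes from ketohydroxylation of a 3-methylbut-2-enoyl ketone.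
5. Pyranone (first ring): enaminone of mesityl oxide plus diketene.

Assumption: the [C@] centre of the given SMILES is (7R) (priorities O > C8 > C6 > CH3); the enantiomer of the Cu(II)–bis(oxazoline) ligand in step 4 is chosen in a first run to give this sense.

**Step 1**
Reactants: 1 mesityl oxide (4-methylpent-3-en-2-one); 2 N,N-dimethylformamide dimethyl acetal
Product: 3 (1E)-1-(dimethylamino)-5-methylhexa-1,4-dien-3-one
Conditions: 2 (1.5 equiv), neat, 100 °C, MeOH distilled off
Reagents that add atoms: none
Why: Amide-acetal (DMF-DMA) condensation at the acetyl CH3 of the methyl ketone gives the E-enaminone and installs the future C1; no stereocentre is formed.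

**Step 2**
Reactants: 3 (1E)-1-(dimethylamino)-5-methylhexa-1,4-dien-3-one; 4 diketene
Product: 5 6-methyl-3-(3-methylbut-2-enoyl)-4H-pyran-4-one
Conditions: 4 (1.3 equiv), PhMe, 0 → 80 °C, N2 sweep; AcOH (cat.)
Reagents that add atoms: none
Why: Enamine–diketene annulation: C-acetoacetylation of the nucleophilic enaminone α-carbon, O-cyclisation onto the iminium carbon and loss of Me2NH build the 4-pyranone ring, with the 3-acyl/6-methyl pattern fixed by the polarity of both partners.

**Step 3**
Reactants: 5 6-methyl-3-(3-methylbut-2-enoyl)-4H-pyran-4-one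
Product: 6 3-(3-hydroxy-3-methyl-2-oxobutanoyl)-6-methyl-4H-pyran-4-one
Conditions: RuCl3 (1 mol%), Oxone, NaHCO3, EtOAc/MeCN/H2O, 23 °C
Reagents that add atoms: potassium peroxymonosulfate (active component of Oxone), [K+].[O-]S(=O)(=O)OO
Why: RuO4-catalysed ketohydroxylation of the trisubstituted enone C=C, in which the CH carbon necessarily becomes the ketone and the CMe2 carbon the tertiary alcohol, gives the achiral α-diketone carbinol while the electron-poor acylpyranone is left alone.

**Step 4**
Reactants: 6 3-(3-hydroxy-3-methyl-2-oxobutanoyl)-6-methyl-4H-pyran-4-one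
Product: 7 3-[(2R)-2-hydroxy-2-methyl-3-oxobutanoyl]-6-methyl-4H-pyran-4-one
Conditions: Cu(OTf)2 (10 mol%), t-Bu-box (11 mol%, enantiomer chosen for the (R)-alcohol), 4 Å MS, CH2Cl2, 0 °C
Reagents that add atoms: none
Why: Proposed new method: two-point binding of the s-cis 1,2-diketone to the chiral Cu(II)–bis(oxazoline) activates the ketone next to the carbinol, and one of the two enantiotopic methyl groups of the CMe2OH carbon migrates to it (1,2-shift; the carbinol carbon becomes the acetyl C=O), which creates the (R)-tertiary alcohol under catalyst control and is driven by loss of the α-dicarbonyl; the closest known reaction type is the chiral Lewis-acid-catalysed enantioselective α-ketol (acyloin) rearrangement of tertiary β-hydroxy-α-keto esters, not yet shown for an α-diketone bearing a pyranonyl acyl group.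

**Step 5**
Reactants: 7 3-[(2R)-2-hydroxy-2-methyl-3-oxobutanoyl]-6-methyl-4H-pyran-4-one
Product: 9 (7R)-7-hydroxy-3,7-dimethyl-6H-isochromene-6,8(7H)-dione, via furopyrylium triflate 8 (not isolated)
Conditions: Tf2O (1.05 equiv), 2,6-di-tert-butyl-4-methylpyridine, CH2Cl2, −78 → 0 °C; then i-Pr2NEt, 0 → 23 °C
Reagents that add atoms: none
Why: Proposed new method: O-activation of the pyranone carbonyl lets the tertiary OH close by ipso-substitution to the bicyclic 4-alkoxypyrylium 8, in which the acetyl enol can reach only the γ-carbon C4a (attack at C1 would need a bridgehead alkene), so addition–elimination with loss of the C7 oxygen from C4a forms the C4a=C5 bond and the six-membered carbocycle (furanone-to-cyclohexadienone ring switch) without touching C7; the closest known reaction type is the Knoevenagel-type γ-substitution of O-activated 4-pyranones (4-alkoxy- or 4-acyloxypyrylium salts) by C–H acids to give 4-ylidene-4H-pyrans.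

**Step 6**
Reactants: 10 tert-butyl acetate; 11 1,6-dibromohexane
Product: 13 tert-butyl 8-bromooctanoate, via lithium ester enolate 12 (not isolated)
Conditions: LDA, THF, −78 °C; then 11 (4 equiv), DMPU, −78 → 23 °C
Reagents that add atoms: none
Why: Ester enolate SN2 alkylation, with the dibromide in excess so that only one C–Br bond reacts.

**Step 7**
Reactants: 14 hept-1-yne; 15 3-bromoprop-1-yne (propargyl bromide)
Product: 17 deca-1,4-diyne, via heptynylmagnesium bromide 16 (not isolated)
Conditions: EtMgBr, THF, 45 °C; then CuCl (5 mol%), 15 (1.2 equiv), 45 °C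
Reagents that add atoms: none
Why: Copper-catalysed propargylic substitution of an alkynyl Grignard reagent, the classical route to skipped (1,4-) diynes.

**Step 8**
Reactants: 13 tert-butyl 8-bromooctanoate; 17 deca-1,4-diyne
Product: 18 tert-butyl octadeca-9,12-diynoate
Conditions: [(π-allyl)PdCl]2 (2.5 mol%), 1,3-di(1-adamantyl)imidazolium chloride (5 mol%), CuI (7.5 mol%), Cs2CO3, DMF/Et2O, 45 °C
Reagents that add atoms: none
Why: Sonogashira-type Pd/NHC–Cu coupling of an unactivated primary alkyl bromide with a terminal alkyne under mild carbonate base, which tolerates the tert-butyl ester and the skipped diyne.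

**Step 9**
Reactants: 18 tert-butyl octadeca-9,12-diynoate
Product: 19 tert-butyl (9Z,12Z)-octadeca-9,12-dienoate
Conditions: H2 (1 atm), Lindlar catalyst, quinoline, hexane/EtOAc, 23 °C
Reagents that add atoms: none
Why: Lindlar semihydrogenation adds H2 syn to each alkyne and so sets both Z double bonds.

**Step 10**
Reactants: 19 tert-butyl (9Z,12Z)-octadeca-9,12-dienoate; 9 (7R)-7-hydroxy-3,7-dimethyl-6H-isochromene-6,8(7H)-dione
Product: 21 (7R)-3,7-dimethyl-6,8-dioxo-7,8-dihydro-6H-isochromen-7-yl (9Z,12Z)-octadeca-9,12-dienoate, via linoleoyl chloride 20 (not isolated)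
Conditions: SOCl2, CH2Cl2, 23 °C, evaporate; then 9, DMAP (0.3 equiv), pyridine, CH2Cl2, 0 → 23 °C
Reagents that add atoms: none
Why: SOCl2 converts the tert-butyl ester directly into the acid chloride, and DMAP-catalysed acylation (nucleophilic catalysis) of the tertiary C7–OH forms the ester without breaking any bond at the stereocentre, so (R) is retained.

**Compound list**
1 | mesityl oxide (4-methylpent-3-en-2-one) | CC(=O)C=C(C)C | starting material
2 | N,N-dimethylformamide dimethyl acetal | COC(OC)N(C)C | starting material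
3 | (1E)-1-(dimethylamino)-5-methylhexa-1,4-dien-3-one | CN(C)/C=C/C(=O)C=C(C)C | intermediate
4 | diketene (4-methylideneoxetan-2-one) | C=C1CC(=O)O1 | starting material
5 | 6-methyl-3-(3-methylbut-2-enoyl)-4H-pyran-4-one | CC(C)=CC(=O)C1=COC(C)=CC1=O | intermediate
6 | 3-(3-hydroxy-3-methyl-2-oxobutanoyl)-6-methyl-4H-pyran-4-one | CC(C)(O)C(=O)C(=O)C1=COC(C)=CC1=O | intermediate
7 | 3-[(2R)-2-hydroxy-2-methyl-3-oxobutanoyl]-6-methyl-4H-pyran-4-one | CC(=O)[C@@](C)(O)C(=O)C1=COC(C)=CC1=O | intermediate
8 | (2R)-2-acetyl-2,6-dimethyl-3-oxo-2,3-dihydrofuro[3,2-c]pyran-5-ium trifluoromethanesulfonate | CC(=O)[C@@]1(C)OC2=CC(C)=[O+]C=C2C1=O.[O-]S(=O)(=O)C(F)(F)F | intermediate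
9 | (7R)-7-hydroxy-3,7-dimethyl-6H-isochromene-6,8(7H)-dione | O[C@]1(C)C(=O)C=C2C=C(C)OC=C2C1=O | intermediate
10 | tert-butyl acetate | CC(=O)OC(C)(C)C | starting material
11 | 1,6-dibromohexane | BrCCCCCCBr | starting material
12 | lithium 1-tert-butoxyethen-1-olate | [Li+].[O-]C(=C)OC(C)(C)C | intermediate
13 | tert-butyl 8-bromooctanoate | CC(C)(C)OC(=O)CCCCCCCBr | intermediate
14 | hept-1-yne | CCCCCC#C | starting material
15 | 3-bromoprop-1-yne (propargyl bromide) | C#CCBr | starting material
16 | hept-1-yn-1-ylmagnesium bromide | CCCCCC#C[Mg]Br | intermediate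
17 | deca-1,4-diyne | CCCCCC#CCC#C | intermediate
18 | tert-butyl octadeca-9,12-diynoate | CCCCCC#CCC#CCCCCCCCC(=O)OC(C)(C)C | intermediate
19 | tert-butyl (9Z,12Z)-octadeca-9,12-dienoate | CCCCC/C=C\C/C=C\CCCCCCCC(=O)OC(C)(C)C | intermediate
20 | (9Z,12Z)-octadeca-9,12-dienoyl chloride | CCCCC/C=C\C/C=C\CCCCCCCC(Cl)=O | intermediate
21 | (7R)-3,7-dimethyl-6,8-dioxo-7,8-dihydro-6H-isochromen-7-yl (9Z,12Z)-octadeca-9,12-dienoate | CCCCC/C=C\C/C=C\CCCCCCCC(=O)O[C@]1(C)C(=O)C=C2C=C(C)OC=C2C1=O | target

**Totals**
Total step count: 10. Longest linear sequence: 6 steps (steps 1, 2, 3, 4, 5, 10).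

**Three steps most likely to fail**

Step 4 (proposed new step). The copper may bind the pyranone/C8 carbonyl pair instead of the 1,2-diketone, and the product α-ketol could equilibrate further and lose ee. The fallback sets the stereocentre by known chemistry, sets out from 2 and 4, and comes back at 7. Commercial 3-methylpentane-2,4-dione is condensed with 2 to (1E)-1-(dimethylamino)-4-methylhex-1-ene-3,5-dione F1. F1 is annulated with 4 as in step 2 to 2-methyl-1-(6-methyl-4-oxo-4H-pyran-3-yl)butane-1,3-dione F2. A catalytic enantioselective α-hydroxylation of this 2-substituted 1,3-diketone then gives 7 directly; this is a known reaction class for α-substituted β-dicarbonyls (cinchona alkaloid with cumene hydroperoxide, or a chiral N,N'-dioxide–metal complex with an oxaziridine).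

Step 5 (proposed new step). The methyl ketone may add to C1 of the acylpyranone instead of C4a if bicyclic 8 does not form cleanly. The fallback masks C1, sets out from 7 and comes back at 9. Chemoselective conjugate reduction of the doubly activated ring C=C with a Hantzsch ester gives 3-[(2R)-2-hydroxy-2-methyl-3-oxobutanoyl]-6-methyl-2,3-dihydro-4H-pyran-4-one F3. Acid-mediated intramolecular aldol condensation (TsOH, PhMe, Dean–Stark) of its methyl ketone with the ring carbonyl gives (7R)-7-hydroxy-3,7-dimethyl-1H-isochromene-6,8(5H,7H)-dione F4. DDQ dehydrogenation across C1–H/C5–H returns 9.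

Step 3. RuO4 may over-oxidise the α-ketol (C–C cleavage) or attack the pyranone enol ether. The fallback goes stepwise, sets out from 5 and comes back at 6. Upjohn dihydroxylation (cat. OsO4, NMO, acetone/H2O) of the enone double bond gives 3-(2,3-dihydroxy-3-methylbutanoyl)-6-methyl-4H-pyran-4-one F5. Its secondary alcohol is then oxidised to the ketone with IBX (or Cu(OAc)2/NH4NO3) to give 6.

**Further compounds**
F1 | step 4 | (1E)-1-(dimethylamino)-4-methylhex-1-ene-3,5-dione (racemic) | CN(C)/C=C/C(=O)C(C)C(C)=O
F2 | step 4 | 2-methyl-1-(6-methyl-4-oxo-4H-pyran-3-yl)butane-1,3-dione (racemic) | CC(=O)C(C)C(=O)C1=COC(C)=CC1=O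
F3 | step 5 | 3-[(2R)-2-hydroxy-2-methyl-3-oxobutanoyl]-6-methyl-2,3-dihydro-4H-pyran-4-one (mixture of epimers at ring C3) | CC(=O)[C@@](C)(O)C(=O)C1COC(C)=CC1=O
F4 | step 5 | (7R)-7-hydroxy-3,7-dimethyl-1H-isochromene-6,8(5H,7H)-dione | O[C@]1(C)C(=O)CC2=C(COC(C)=C2)C1=O
F5 | step 3 | 3-(2,3-dihydroxy-3-methylbutanoyl)-6-methyl-4H-pyran-4-one (racemic) | CC(C)(O)C(O)C(=O)C1=COC(C)=CC1=O
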